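All runs are simulated with constants of no real substance, noise included.

**One step.** In a one-step world, substrate + reagent → target, each turn uses one of each, so target cannot pass the smaller charge. The givens fold into one number, E = 0.700, the equivalents of reagent charged per substrate charged in the flask. Since 21.7 mM of reagent stands below 31 mM of substrate, reagent is the limiting reagent of the flask, and E read as a share of the substrate charged gives its ceiling for target, 70.0%.

| setting | dawn | flask |
|---|---|---|
| substrate | 31 mM (fed, over 40 min) | 31 mM (fed, over 40 min) |
| reagent | 33 mM | 21.7 mM |
| remark | run made earlier |  |
| time |  | 10 h |

dawn run (percent of the substrate charged)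

| time / min | target / % |
|---|---|
| 5.00 | 0 |
| 8.00 | 1 |
| 12.0 | 0 |
| 15.0 | 2 |
| 25.0 | 6 |
| 40.0 | 12 |
| 60.0 | 18 |

(each reading ± 1.5 percentage points)

- percent here means substrate units held: one side product counts as two
- what is said of target includes idle adduct
- the numbers in the tables scatter with a standard deviation of 1.5 percentage points
- candidate steps: substrate + reagent <-> target; 2 substrate -> side product; 2 reagent -> self-condensation product; reagent + target <-> idle adduct
- percentages count the whole charge, also what has not yet gone in

1. time up to 10 h at which target stands highest
2. the amount of target, in percent of the substrate charged, at that time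

**Testing it.** The dawn run has E = 1.06, so its ceiling is the full substrate charge, yet its reading stands at 18% after 60.0 min, having risen 6 percentage points in the last 20.0 min. E carries no clock, so one number is not enough for the peak time. The candidate back step and the self-condensation of reagent may hold target lower. The reckoning here commits to a bound: target in the flask stays at or below 70.0%.

**The result.** The forecast gives 50% at 10 h, with target “probably still creeping upward”. The flask gives 20.6% at 3.79 h.

    substrate + reagent ⇌ target (K = 97.0 M⁻¹, k = 22.0 M⁻¹ h⁻¹)
    2 substrate → side product (k = 0.340 M⁻¹ h⁻¹)
    2 reagent → self-condensation product (k = 28.0 M⁻¹ h⁻¹)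
    reagent + target ⇌ idle adduct, settled at all times (K = 61.0 M⁻¹)

**Second flask.** The flask reaches 29.4% of its ceiling, with 11.4% of its reagent and 74.8% of its substrate still there at the best time, and target is down to 17.8% at 10.0 h. A neighbouring flask with 12 mM of substrate has E = 1.81, so its ceiling is 100%. Its highest target is 26.0% of the substrate charged. At 10.0 h this neighbour holds 74.7% of its substrate and 9.18% of its reagent.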